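**Retrosynthetic overview** (labdane numbering throughout)

- The C15 silyl ether, the C7 acetate and the C17 methyl group are removed in that order, leading back to a 7β-silyloxy-17-nor-8-ketone. The methyl group enters equatorially, which gives the axial 8β-OH.
- Ring B is opened at C7–C8: an intramolecular Henry reaction of a C8 nitromethyl group on a C7 aldehyde, followed by a Nef reaction to the C8 ketone. C9 is corrected next to that ketone.
- Key disconnection: C5–C6 and C9–C10 are made in one operation, by copper-catalysed vinyl addition to 2,4,4-trimethylcyclohex-2-en-1-one and trapping of the enolate with the C8–C15 nitro-olefin. The strategy rests on C5 and the quaternary C10 of ring A being vicinal and trans and carrying the two arms of ring B (C6–C7 and C9–C8).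
- The nitro-olefin comes from geraniol by silylation, cleavage of the 6,7-alkene, Henry reaction with nitromethane and dehydration.
- Ring order: ring A is bought as the enone; ring B is the only ring closed (step 11).

Key step: step 6

Assumption: C15 is carried as the tert-butyldiphenylsilyl ether so that a triethylsilyl group at O-7 can later be removed beside it, and geraniol is used as the start because it is silylated directly.

**Step 1**
Reactants: 1 geraniol
Product: 2 geranyl tert-butyldiphenylsilyl ether
Conditions: t-BuPh2SiCl, imidazole, CH2Cl2, 0 °C → rt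
Reagents that add atoms: tert-butyl(chloro)diphenylsilane, CC(C)(C)[Si](Cl)(c1ccccc1)c1ccccc1
Why: silyl ether formation at the primary allylic alcohol; no stereocentre is formed and the E-alkene is untouched.

**Step 2**
Reactants: 2 geranyl tert-butyldiphenylsilyl ether
Product: 3 6,7-epoxygeranyl tert-butyldiphenylsilyl ether (racemic)
Conditions: mCPBA (1.05 equiv), NaHCO3, CH2Cl2, −20 → 0 °C
Reagents that add atoms: 3-chloroperoxybenzoic acid, OOC(=O)c1cccc(Cl)c1
Why: Prilezhaev epoxidation should select the electron-richer distal 6,7-alkene because the 2,3-alkene is deactivated by the allylic silyloxy group; the racemic epoxide centre is destroyed in step 3.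

**Step 3**
Reactants: 3 6,7-epoxygeranyl tert-butyldiphenylsilyl ether
Product: 4 (4E)-6-(tert-butyldiphenylsilyloxy)-4-methylhex-4-enal
Conditions: H5IO6, THF/H2O, 0 °C
Reagents that add atoms: none
Why: periodic acid hydrolyses the trisubstituted epoxide to the glycol and cleaves it in the same pot (glycol cleavage), releasing acetone and the C9 aldehyde without touching the allylic silyl ether or the trisubstituted alkene.

**Step 4**
Reactants: 4 (4E)-6-(tert-butyldiphenylsilyloxy)-4-methylhex-4-enal; 5 nitromethane
Product: 6 (5E)-7-(tert-butyldiphenylsilyloxy)-5-methyl-1-nitrohept-5-en-2-ol (racemic)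
Conditions: 5 (5 equiv), 1,1,3,3-tetramethylguanidine (0.1 equiv), THF, 0 °C → rt
Reagents that add atoms: none
Why: base-catalysed Henry (nitro-aldol) addition to an unhindered aliphatic aldehyde; the carbinol centre forms racemic and is removed in step 5.

**Step 5**
Reactants: 6 (5E)-7-(tert-butyldiphenylsilyloxy)-5-methyl-1-nitrohept-5-en-2-ol
Product: 8 side-chain nitro-olefin tert-butyl{[(2E,6E)-3-methyl-7-nitrohepta-2,6-dien-1-yl]oxy}diphenylsilane, via mesylate 7 (not isolated)
Conditions: MsCl, Et3N, CH2Cl2, −20 → 0 °C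
Reagents that add atoms: none
Why: mesylation followed by E1cB elimination through the nitronate should give the conjugated nitro-olefin as the thermodynamically favoured E isomer.

**Step 6**
Reactants: 9 2,4,4-trimethylcyclohex-2-en-1-one; 10 vinylmagnesium bromide; 8 side-chain nitro-olefin
Product: 13 ring A ketone (2S,3S)-2-[(2S,5E)-7-(tert-butyldiphenylsilyloxy)-5-methyl-1-nitrohept-5-en-2-yl]-2,4,4-trimethyl-3-vinylcyclohexan-1-one, via magnesium enolate 11 (not isolated), via magnesium nitronate 12 (not isolated)
Conditions: CuBr·SMe2 (5 mol %), (R)-1-[(S)-2-(diphenylphosphino)ferrocenyl]ethyldicyclohexylphosphine or its enantiomer (6 mol %), 10 (1.2 equiv), t-BuOMe, −75 °C; then 8 (1.3 equiv) in THF, −78 → −40 °C; AcOH, −78 °C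
Reagents that add atoms: none
Why: Proposed new method: the monovalent copper–diphosphine complex takes the vinyl group from the Grignard reagent and delivers it to the β-carbon (C5) of enone 9, leaving the regiodefined tetrasubstituted magnesium enolate 11, which attacks the β-carbon (C9) of nitro-olefin 8 through C10 to give nitronate 12, protonated on carbon by AcOH. The closest known reaction type is the copper-catalysed asymmetric conjugate addition of Grignard reagents to cyclic enones with ferrocenyl diphosphines followed by Michael trapping of the magnesium enolate; new here is the α-methyl-γ,γ-dimethyl enone, whose enolate has to form a quaternary carbon flanked by C4 and C5. No ring is closed in this step. C5 is set by the chiral ligand (the antipode that gives 5S is chosen), C10 by approach of the nitro-olefin anti to the C5 vinyl group, which makes the two new C–C bonds trans, and C9 by a synclinal arrangement with the nitro group over the O–Mg unit, the chain pointing away from the ring and H-9 over it. That arrangement is predicted to give the 9S epimer, which after ring closure has H-9 on the β face, opposite to the target; the selectivity at C9 need not be high because step 14 resets this centre. The step needs 1,4- over 1,2-addition (copper catalysis at low temperature), C- over O-attack of the enolate (a nitro-olefin is soft, unhindered at its β-carbon and among the few acceptors electrophilic enough for so hindered a donor) and a single Michael event (the magnesium nitronate is a poor donor at −78 °C and is quenched cold).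

**Step 7**
Reactants: 13 ring A ketone
Product: 14 tosylhydrazone of 13
Conditions: TsNHNH2 (1.5 equiv), pyridinium p-toluenesulfonate (cat.), EtOH, 70 °C
Reagents that add atoms: 4-methylbenzenesulfonohydrazide, Cc1ccc(cc1)S(=O)(=O)NN
Why: acid-catalysed hydrazone formation at the only carbonyl group; no stereocentre is affected because C10 is quaternary.

**Step 8**
Reactants: 14 tosylhydrazone of 13
Product: 16 8-nitro-7,8-seco-17-nor-9-epi-labda-6,13E-dien-15-yl tert-butyldiphenylsilyl ether, via boryl hydrazide 15 (not isolated)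
Conditions: catecholborane (3 equiv), CHCl3, 0 °C → rt; then NaOAc·3H2O, reflux
Reagents that add atoms: none
Why: Caglioti-type tosylhydrazone reduction: catecholborane adds hydride to C=N, acetate-induced loss of sulfinate gives the alkyldiazene, and loss of N2 leaves the C1 methylene, while the nitro group, both alkenes and the silyl ether should be inert to catecholborane at this temperature.

**Step 9**
Reactants: 16 8-nitro-7,8-seco-17-nor-9-epi-labda-6,13E-dien-15-yl tert-butyldiphenylsilyl ether
Product: 18 primary C7 alcohol, via alkylborane 17 (not isolated)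
Conditions: 9-BBN (1.5 equiv), THF, 0 → 40 °C; then pH 7 phosphate buffer, 30 % H2O2, 0 °C → rt
Reagents that add atoms: hydrogen peroxide, OO
Why: hydroboration–oxidation: 9-BBN adds anti-Markovnikov and should react with the monosubstituted vinyl group far faster than with the trisubstituted C13=C14 alkene, and the neutral peroxide work-up avoids nitronate formation.

**Step 10**
Reactants: 18 primary C7 alcohol
Product: 19 C7 aldehyde
Conditions: Dess–Martin periodinane, NaHCO3, CH2Cl2, 0 °C → rt
Reagents that add atoms: none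
Why: Dess–Martin oxidation stops at the aldehyde under buffered, non-basic conditions, so the nitromethyl group should not yet react.

**Step 11**
Reactants: 19 C7 aldehyde
Product: 20 8α-nitro-17-nor-9-epi-labd-13E-ene-7β,15-diol 15-(tert-butyldiphenylsilyl) ether
Conditions: DBU (0.2 equiv), MeCN, 0 °C → rt
Reagents that add atoms: none
Why: intramolecular Henry reaction (6-exo-trig attack of the C8 nitronate on the C7 aldehyde) closes ring B trans-fused because C5 and C10 are already fixed, and being reversible it should settle on the diequatorial 7β-OH/8α-NO2 isomer, the axial positions at C8 and C7 being penalised by the C10 methyl group and by the axial C9 chain.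

**Step 12**
Reactants: 20 nitro alcohol
Product: 21 7β-triethylsilyl ether of 20
Conditions: Et3SiCl, imidazole, DMF, 0 °C → rt
Reagents that add atoms: chlorotriethylsilane, CC[Si](Cl)(CC)CC
Why: silyl ether formation under mild conditions that should not trigger retro-Henry cleavage or dehydration; the ether blocks both pathways in the Nef step.

**Step 13**
Reactants: 21 7β-triethylsilyl ether of 20
Product: 23 7β-(triethylsilyloxy)-15-(tert-butyldiphenylsilyloxy)-17-nor-9-epi-labd-13E-en-8-one, via potassium nitronate 22 (not isolated)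
Conditions: KOtBu (1.05 equiv), THF, 0 °C; then aq TiCl3, NH4OAc buffer (pH 5–6), THF/H2O, 0 °C → rt
Reagents that add atoms: water, O
Why: reductive Nef reaction: trivalent titanium reduces the nitronate to the imine, which hydrolyses in the buffered medium to the C8 ketone, and unlike oxidative Nef variants this should leave the C13=C14 alkene and both silyl ethers untouched.

**Step 14**
Reactants: 23 9-epi ketone
Product: 24 7β-(triethylsilyloxy)-15-(tert-butyldiphenylsilyloxy)-17-norlabd-13E-en-8-one (H-9 α, side chain equatorial)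
Conditions: KOtBu (0.3 equiv), t-BuOH/THF, rt
Reagents that add atoms: none
Why: base-mediated epimerisation through the C8–C9 enolate: reprotonation should occur axially on the α face, anti to the axial C10 methyl group, giving the 9α-H ketone with an equatorial side chain, which is also expected to be the more stable isomer because the axial chain of 23 has syn-axial contacts with H-1α, H-5α and H-7α; the equatorial 7β-silyloxy group should persist because axial deprotonation and reprotonation at C7 return the same isomer.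

**Step 15**
Reactants: 24 8-ketone
Product: 25 7β-(triethylsilyloxy)-15-(tert-butyldiphenylsilyloxy)labd-13E-en-8β-ol (8α-CH3)
Conditions: CeCl3 (anhydrous, 2.5 equiv), MeMgBr (2.5 equiv), THF, −78 → −20 °C; sat. aq NH4Cl
Reagents that add atoms: methylmagnesium bromide, C[Mg]Br
Why: organocerium 1,2-addition suppresses enolisation of the hindered ketone, and the reagent should enter equatorially from the α face because the axial β trajectory is blocked by the axial C10 methyl group, which sets C8 with 8α-CH3 and axial 8β-OH.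

**Step 16**
Reactants: 25 tertiary alcohol
Product: 26 15-(tert-butyldiphenylsilyloxy)labd-13E-ene-7β,8β-diol
Conditions: pyridinium p-toluenesulfonate (0.2 equiv), MeOH/CH2Cl2, 0 °C → rt
Reagents that add atoms: none
Why: acid-catalysed methanolysis removes the triethylsilyl ether selectively, the primary tert-butyldiphenylsilyl ether being far more stable to mild acid and the tertiary alcohol not ionising under these conditions.

**Step 17**
Reactants: 26 7β,8β-diol
Product: 27 7β-acetoxy-15-(tert-butyldiphenylsilyloxy)labd-13E-en-8β-ol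
Conditions: Ac2O, pyridine, DMAP (cat.), CH2Cl2, rt
Reagents that add atoms: acetic anhydride, CC(=O)OC(C)=O
Why: DMAP-catalysed acylation should esterify the secondary equatorial 7β-OH only, the tertiary axial 8β-OH being too hindered to react at room temperature.

**Step 18**
Reactants: 27 silyl-protected acetate
Product: 28 target, (5S,7S,8R,9R,10S)-7-acetoxylabd-13E-ene-8,15-diol
Conditions: Bu4NF, AcOH (1:1), THF, 0 °C → rt
Reagents that add atoms: none
Why: fluoride-induced silyl ether cleavage, buffered with AcOH so that no alkoxide can trigger acetyl migration or ester cleavage.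

**Compound list**

1 | geraniol, (2E)-3,7-dimethylocta-2,6-dien-1-ol | CC(C)=CCC/C(C)=C/CO | starting material
2 | geranyl tert-butyldiphenylsilyl ether | CC(C)=CCC/C(C)=C/CO[Si](c1ccccc1)(c1ccccc1)C(C)(C)C | intermediate
3 | 6,7-epoxygeranyl tert-butyldiphenylsilyl ether (racemic at the epoxide carbon) | CC1(C)OC1CC/C(C)=C/CO[Si](c1ccccc1)(c1ccccc1)C(C)(C)C | intermediate
4 | (4E)-6-(tert-butyldiphenylsilyloxy)-4-methylhex-4-enal | O=CCC/C(C)=C/CO[Si](c1ccccc1)(c1ccccc1)C(C)(C)C | intermediate
5 | nitromethane | C[N+](=O)[O-] | starting material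
6 | (5E)-7-(tert-butyldiphenylsilyloxy)-5-methyl-1-nitrohept-5-en-2-ol (racemic) | [O-][N+](=O)CC(O)CC/C(C)=C/CO[Si](c1ccccc1)(c1ccccc1)C(C)(C)C | intermediate
7 | methanesulfonate of 6 (racemic, not isolated) | [O-][N+](=O)CC(OS(C)(=O)=O)CC/C(C)=C/CO[Si](c1ccccc1)(c1ccccc1)C(C)(C)C | intermediate
8 | side-chain nitro-olefin (C8–C15), tert-butyl{[(2E,6E)-3-methyl-7-nitrohepta-2,6-dien-1-yl]oxy}diphenylsilane | [O-][N+](=O)/C=C/CC/C(C)=C/CO[Si](c1ccccc1)(c1ccccc1)C(C)(C)C | intermediate
9 | 2,4,4-trimethylcyclohex-2-en-1-one | CC1=CC(C)(C)CCC1=O | starting material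
10 | vinylmagnesium bromide | C=C[Mg]Br | starting material
11 | bromomagnesium (3S)-2,4,4-trimethyl-3-vinylcyclohex-1-en-1-olate (not isolated) | C=C[C@H]1C(C)(C)CCC(O[Mg]Br)=C1C | intermediate
12 | bromomagnesium nitronate of 13 (not isolated) | C=C[C@H]1C(C)(C)CCC(=O)[C@]1(C)[C@H](CC/C(C)=C/CO[Si](c2ccccc2)(c2ccccc2)C(C)(C)C)C=[N+]([O-])O[Mg]Br | intermediate
13 | ring A ketone, (2S,3S)-2-[(2S,5E)-7-(tert-butyldiphenylsilyloxy)-5-methyl-1-nitrohept-5-en-2-yl]-2,4,4-trimethyl-3-vinylcyclohexan-1-one; vinyl and nitroalkyl chain trans | C=C[C@H]1C(C)(C)CCC(=O)[C@]1(C)[C@H](CC/C(C)=C/CO[Si](c2ccccc2)(c2ccccc2)C(C)(C)C)C[N+](=O)[O-] | intermediate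
14 | tosylhydrazone of 13 (C=N geometry not defined) | C=C[C@H]1C(C)(C)CCC(=NNS(=O)(=O)c2ccc(C)cc2)[C@]1(C)[C@H](CC/C(C)=C/CO[Si](c2ccccc2)(c2ccccc2)C(C)(C)C)C[N+](=O)[O-] | intermediate
15 | N-(1,3,2-benzodioxaborol-2-yl) tosylhydrazide from 14 (C1 epimers, centre lost in the same operation, not isolated) | C=C[C@H]1C(C)(C)CCC(N(NS(=O)(=O)c2ccc(C)cc2)B2Oc3ccccc3O2)[C@]1(C)[C@H](CC/C(C)=C/CO[Si](c2ccccc2)(c2ccccc2)C(C)(C)C)C[N+](=O)[O-] | intermediate
16 | 8-nitro-7,8-seco-17-nor-9-epi-labda-6,13E-dien-15-yl tert-butyldiphenylsilyl ether (ring A 5S,10S; C9 S) | C=C[C@H]1C(C)(C)CCC[C@]1(C)[C@H](CC/C(C)=C/CO[Si](c2ccccc2)(c2ccccc2)C(C)(C)C)C[N+](=O)[O-] | intermediate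
17 | B-alkyl-9-borabicyclo[3.3.1]nonane from 16, boron on C7 (not isolated) | B1(C2CCCC1CCC2)CC[C@H]3C(C)(C)CCC[C@]3(C)[C@H](CC/C(C)=C/CO[Si](c4ccccc4)(c4ccccc4)C(C)(C)C)C[N+](=O)[O-] | intermediate
18 | 8-nitro-7,8-seco-17-nor-9-epi-labd-13E-ene-7,15-diol 15-(tert-butyldiphenylsilyl) ether | OCC[C@H]1C(C)(C)CCC[C@]1(C)[C@H](CC/C(C)=C/CO[Si](c2ccccc2)(c2ccccc2)C(C)(C)C)C[N+](=O)[O-] | intermediate
19 | 15-(tert-butyldiphenylsilyloxy)-8-nitro-7,8-seco-17-nor-9-epi-labd-13E-en-7-al | O=CC[C@H]1C(C)(C)CCC[C@]1(C)[C@H](CC/C(C)=C/CO[Si](c2ccccc2)(c2ccccc2)C(C)(C)C)C[N+](=O)[O-] | intermediate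
20 | 8α-nitro-17-nor-9-epi-labd-13E-ene-7β,15-diol 15-(tert-butyldiphenylsilyl) ether (5α-H, 10β-CH3, 7β-OH and 8α-NO2 equatorial, H-9 β, side chain axial) | O[C@H]1C[C@H]2C(C)(C)CCC[C@]2(C)[C@H](CC/C(C)=C/CO[Si](c3ccccc3)(c3ccccc3)C(C)(C)C)[C@@H]1[N+](=O)[O-] | intermediate
21 | 7β-triethylsilyl ether of 20 | CC[Si](CC)(CC)O[C@H]1C[C@H]2C(C)(C)CCC[C@]2(C)[C@H](CC/C(C)=C/CO[Si](c3ccccc3)(c3ccccc3)C(C)(C)C)[C@@H]1[N+](=O)[O-] | intermediate
22 | potassium nitronate of 21 (not isolated) | CC[Si](CC)(CC)O[C@H]1C[C@H]2C(C)(C)CCC[C@]2(C)[C@H](CC/C(C)=C/CO[Si](c3ccccc3)(c3ccccc3)C(C)(C)C)C1=[N+]([O-])[O-].[K+] | intermediate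
23 | 7β-(triethylsilyloxy)-15-(tert-butyldiphenylsilyloxy)-17-nor-9-epi-labd-13E-en-8-one (H-9 β) | CC[Si](CC)(CC)O[C@H]1C[C@H]2C(C)(C)CCC[C@]2(C)[C@H](CC/C(C)=C/CO[Si](c3ccccc3)(c3ccccc3)C(C)(C)C)C1=O | intermediate
24 | 7β-(triethylsilyloxy)-15-(tert-butyldiphenylsilyloxy)-17-norlabd-13E-en-8-one (H-9 α, side chain equatorial) | CC[Si](CC)(CC)O[C@H]1C[C@H]2C(C)(C)CCC[C@]2(C)[C@@H](CC/C(C)=C/CO[Si](c3ccccc3)(c3ccccc3)C(C)(C)C)C1=O | intermediate
25 | 7β-(triethylsilyloxy)-15-(tert-butyldiphenylsilyloxy)labd-13E-en-8β-ol (8α-CH3) | CC[Si](CC)(CC)O[C@H]1C[C@H]2C(C)(C)CCC[C@]2(C)[C@@H](CC/C(C)=C/CO[Si](c3ccccc3)(c3ccccc3)C(C)(C)C)[C@@]1(C)O | intermediate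
26 | 15-(tert-butyldiphenylsilyloxy)labd-13E-ene-7β,8β-diol | O[C@H]1C[C@H]2C(C)(C)CCC[C@]2(C)[C@@H](CC/C(C)=C/CO[Si](c3ccccc3)(c3ccccc3)C(C)(C)C)[C@@]1(C)O | intermediate
27 | 7β-acetoxy-15-(tert-butyldiphenylsilyloxy)labd-13E-en-8β-ol | CC(=O)O[C@H]1C[C@H]2C(C)(C)CCC[C@]2(C)[C@@H](CC/C(C)=C/CO[Si](c3ccccc3)(c3ccccc3)C(C)(C)C)[C@@]1(C)O | intermediate
28 | (5S,7S,8R,9R,10S)-7-acetoxylabd-13E-ene-8,15-diol (7β-OAc, 8β-OH, 8α-CH3) | CC(=O)O[C@H]1C[C@H]2C(C)(C)CCC[C@]2(C)[C@@H](CC/C(C)=C/CO)[C@@]1(C)O | target

**Step count**

Total: 18 steps. Longest linear sequence: 18 steps (geraniol 1 → 28); enone 9 and Grignard reagent 10 enter unchanged at step 6.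

**Steps most likely to fail**

Step 6 (proposed new method). The hindered tetrasubstituted enolate may fail to add to the nitro-olefin, may instead deprotonate it or start its oligomerisation, or the vinyl transfer may proceed with poor enantioselectivity. Fallback with known chemistry, in which the two bond formations are separated: it sets out from 9 and 10, which are combined under the same copper–diphosphine catalysis in the presence of Me3SiCl to give, after isolation, the trimethylsilyl enol ether F1. MeLi in THF at 0 °C converts this into the lithium enolate F2, which at −78 °C adds to 8 (Michael addition of a lithium enolate to a nitro-olefin) to give the lithium nitronate F3. Quenching with AcOH at −78 °C gives 13, where the route is rejoined.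

Step 14. Epimerisation at C9 may stall because H-9 of 23 is equatorial and shielded, and the base may at the same time erode the configuration at C7 by enolisation toward the silyloxy-bearing carbon or by silyl migration. Fallback by directed kinetic protonation instead of equilibration: it sets out from 23, from which HF·pyridine in THF/pyridine removes the triethylsilyl group to give the 9-epi α-hydroxy ketone F4. LiN(iPr)2 (2.5 equiv, THF, −78 → 0 °C) first forms the C7 alkoxide, which blocks deprotonation at C7, and then removes H-9 to give the dilithium alkoxide enolate F5. AcOH at −78 °C should protonate C9 on the α face, anti to the C10 methyl group, and give the α-hydroxy ketone with natural C9 configuration F6. Et3SiCl and imidazole in DMF then return 24.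

Step 7. Condensation at the neopentyl C1 carbonyl, flanked by the fully substituted C10, may be too slow or incomplete. Fallback by radical deoxygenation: it sets out from 13, which NaBH4 in MeOH at 0 °C reduces to the C1 alcohol F7 (either C1 epimer serves). 1,1'-Thiocarbonyldiimidazole and DMAP in toluene at 80 °C give the O-thiocarbonylimidazolide F8, and Bu3SnH with AIBN in toluene at 100 °C (Barton–McCombie deoxygenation, to which a primary nitro group should be inert) gives 16, where the route is rejoined.

**Further compounds**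

F1 | step 6 | trimethylsilyl enol ether, trimethyl{[(3S)-2,4,4-trimethyl-3-vinylcyclohex-1-en-1-yl]oxy}silane | C=C[C@H]1C(C)(C)CCC(O[Si](C)(C)C)=C1C
F2 | step 6 | lithium (3S)-2,4,4-trimethyl-3-vinylcyclohex-1-en-1-olate | C=C[C@H]1C(C)(C)CCC(O[Li])=C1C
F3 | step 6 | lithium nitronate of 13 | C=C[C@H]1C(C)(C)CCC(=O)[C@]1(C)[C@H](CC/C(C)=C/CO[Si](c2ccccc2)(c2ccccc2)C(C)(C)C)C=[N+]([O-])O[Li]
F4 | step 14 | 15-(tert-butyldiphenylsilyloxy)-7β-hydroxy-17-nor-9-epi-labd-13E-en-8-one | O[C@H]1C[C@H]2C(C)(C)CCC[C@]2(C)[C@H](CC/C(C)=C/CO[Si](c3ccccc3)(c3ccccc3)C(C)(C)C)C1=O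
F5 | step 14 | dilithium 7-alkoxide 8(9)-enolate of F4 | [Li]O[C@H]1C[C@H]2C(C)(C)CCC[C@]2(C)C(CC/C(C)=C/CO[Si](c3ccccc3)(c3ccccc3)C(C)(C)C)=C1O[Li]
F6 | step 14 | 15-(tert-butyldiphenylsilyloxy)-7β-hydroxy-17-norlabd-13E-en-8-one (H-9 α) | O[C@H]1C[C@H]2C(C)(C)CCC[C@]2(C)[C@@H](CC/C(C)=C/CO[Si](c3ccccc3)(c3ccccc3)C(C)(C)C)C1=O
F7 | step 7 | C1 alcohol from 13 (C1 epimers) | C=C[C@H]1C(C)(C)CCC(O)[C@]1(C)[C@H](CC/C(C)=C/CO[Si](c2ccccc2)(c2ccccc2)C(C)(C)C)C[N+](=O)[O-]
F8 | step 7 | O-(imidazol-1-ylthiocarbonyl) derivative of F7 (C1 epimers) | C=C[C@H]1C(C)(C)CCC(OC(=S)n2ccnc2)[C@]1(C)[C@H](CC/C(C)=C/CO[Si](c2ccccc2)(c2ccccc2)C(C)(C)C)C[N+](=O)[O-]
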